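**Plan** (chain numbered as the hept-2-enoate, C1 = ester carbon; ring numbered C1′–C6′ from the carbon on C6)

1. Cuts: C2=C3 (Wittig), C4–O (enamine α-oxygenation), C3–C4 (one-carbon homologation), C6–CH3 (conjugate methylation), C5=C6 (Wittig). The C2′=C3′/C4′–OH array is traced back to an allylsilane (oxygen for silicon with 1,3-shift). The ring bonds C1′–C2′ and C5′–C6′ are then cut by [4+2].
2. Enabling feature: in the cyclohexene, the side-chain CH (C1′) and the C(CH3)OH (C4′) are 1,4 to each other with the C=C between them. With the C=C moved to C3′=C4′ this is the "para" adduct of a 3-methylbuta-1,3-diene and a CH2=CH–C(=O)X unit. C2′, the =CH next to C1′, is the diene terminus that can carry silicon.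
3. Forward: silyl diene + chiral acrylimide give the ring (key step). The acyl carbon is grown into C6–C3 by olefination, methyl conjugate addition and homologation. Silicon is exchanged for the trans hydroxyl. A one-pot α-aminoxylation/Wittig reaction joins the C1–C2 ylide fragment, followed by N–O cleavage and acetylation.
4. Stereochemistry: C1′ from the oxazolidinone auxiliary; C2′–Si from the endo rule, relayed anti to C4′–OH; C6 from a copper/Tol-BINAP catalyst matched with the silyl-shielded face; C4 from D-proline; 2E from the stabilised ylide.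

Key step: step 3

Remark (assumptions): a 1-silyl group on a diene is taken to direct regiochemistry only weakly compared with a 3-methyl group. In step 6, (S)-Tol-BINAP is written as the ligand antipode that delivers methyl to the face named there; if a model (E)-enoate shows the opposite sense, (R)-Tol-BINAP is used with no other change.

**Step 1**
Reactants: 1 2-methylbut-1-en-3-yne; 2 dimethyl(phenyl)silane
Product: 3 (E)-dimethyl(3-methylbuta-1,3-dien-1-yl)phenylsilane
Conditions: Pt2[(CH2=CHSiMe2)2O]3 (0.1 mol% zerovalent platinum), P(t-Bu)3 (0.2 mol%), THF, 0 °C to rt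
Reagents that add atoms: none
Why: Platinum-catalysed syn hydrosilylation of the terminal alkyne should place silicon on the terminal carbon and give the E vinylsilane (the bulky phosphine enforces β-E selectivity), the 1,1-disubstituted alkene being far less reactive.

**Step 2**
Reactants: 4 (4S)-4-benzyl-1,3-oxazolidin-2-one; 5 acryloyl chloride
Product: 6 (4S)-3-acryloyl-4-benzyl-1,3-oxazolidin-2-one
Conditions: Et3N, LiCl, THF, −20 °C to rt
Reagents that add atoms: none
Why: LiCl-assisted N-acylation of the oxazolidinone under a mild amine base avoids the strongly basic metal amides that polymerise acrylates.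

**Step 3**
Reactants: 3 (E)-dimethyl(3-methylbuta-1,3-dien-1-yl)phenylsilane; 6 (4S)-3-acryloyl-4-benzyl-1,3-oxazolidin-2-one
Product: 7 (4S)-4-benzyl-3-{[(1S,2S)-2-(dimethylphenylsilyl)-4-methylcyclohex-3-en-1-yl]carbonyl}-1,3-oxazolidin-2-one (silicon cis to the acyl group)
Conditions: Et2AlCl (1.4 equiv), 3 (2 equiv), CH2Cl2, −78 °C
Reagents that add atoms: none
Why: Et2AlCl turns 6 into a cationic aluminium chelate (both carbonyls bound, acryloyl s-cis) that undergoes a concerted but asynchronous normal-demand [4+2] cycloaddition with the s-cis diene, the CH2 terminus of the diene bonding first to the β-carbon. The closest known types are the oxazolidinone-auxiliary Diels–Alder reaction of N-acryloyl imides with isoprene and piperylene, and cycloadditions of 1-silylbutadienes that give allylsilanes. The one ring formed, the cyclohexene, closes by suprafacial–suprafacial union of the four diene carbons with the two alkene carbons, both σ bonds being made in the same event. Ring C1 is controlled by the benzyl group of the auxiliary, which shields one face of the planar chelate so that the diene adds anti to it, and ring C2 by the endo transition state together with the E geometry of the vinylsilane, which places silicon cis to the acyl group. The step needs regiocontrol (acyl-bearing carbon bonded to the silyl-bearing terminus), endo selectivity and facial selectivity; the first is secured by the 3-methyl group, which makes the CH2 terminus the nucleophilic end ("para" orientation) while the 1-silyl group directs only weakly, and the other two by the rigid chelate.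

**Step 4**
Reactants: 7 (the cycloadduct imide)
Product: 8 [(1S,2S)-2-(dimethylphenylsilyl)-4-methylcyclohex-3-en-1-yl]methanol
Conditions: LiBH4, MeOH (1 equiv), Et2O, 0 °C
Reagents that add atoms: none
Why: LiBH4 attacks the exocyclic imide carbonyl (reductive removal of the auxiliary, which is recovered), and neither ring stereocentre is enolised under these conditions.

**Step 5**
Reactants: 8 [(1S,2S)-2-(dimethylphenylsilyl)-4-methylcyclohex-3-en-1-yl]methanol; 9 methyl (triphenylphosphoranylidene)acetate
Product: 11 methyl (2E)-3-[(1S,2R)-2-(dimethylphenylsilyl)-4-methylcyclohex-3-en-1-yl]prop-2-enoate, via aldehyde 10 (not isolated)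
Conditions: 1,1,1-triacetoxy-1,1-dihydro-1,2-benziodoxol-3(1H)-one (DMP), NaHCO3, CH2Cl2, 0 °C to rt; then 9, rt
Reagents that add atoms: none
Why: Periodinane oxidation gives the α-branched aldehyde under buffered, non-epimerising conditions, and the stabilised ylide traps it at once in a Wittig reaction that is E-selective under thermodynamic control.

**Step 6**
Reactants: 11 (the (E)-enoate)
Product: 12 methyl (3R)-3-[(1S,2R)-2-(dimethylphenylsilyl)-4-methylcyclohex-3-en-1-yl]butanoate
Conditions: CuI (2 mol%), (S)-Tol-BINAP (3 mol%), MeMgBr (4 equiv), t-BuOMe, −20 °C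
Reagents that add atoms: methylmagnesium bromide, C[Mg]Br
Why: Copper-catalysed asymmetric conjugate addition of the Grignard reagent to the (E)-enoate should set C3 under control of the Tol-BINAP–copper catalyst, the ligand antipode being the one that delivers methyl to the face anti to the silyl-bearing ring carbon in the H-eclipsed (A1,3-minimised) rotamer, so that catalyst and substrate bias are matched and give 3R.

**Step 7**
Reactants: 12 (the β-methyl ester)
Product: 13 (3R)-3-[(1S,2R)-2-(dimethylphenylsilyl)-4-methylcyclohex-3-en-1-yl]butanal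
Conditions: i-Bu2AlH (1.1 equiv), CH2Cl2, −78 °C
Reagents that add atoms: none
Why: Partial reduction of the methyl ester stops at the tetrahedral aluminium hemiacetal at −78 °C and gives the aldehyde on hydrolysis, with no stereocentre touched.

**Step 8**
Reactants: 13 (the butanal)
Product: 15 (4R)-4-[(1S,2R)-2-(dimethylphenylsilyl)-4-methylcyclohex-3-en-1-yl]pentanal, via enol ether 14 (not isolated)
Conditions: [Ph3PCH2OMe]Cl, KOt-Bu, THF, 0 °C; then 1 M HCl, THF, rt
Reagents that add atoms: (methoxymethyl)triphenylphosphonium chloride, COC[P+](c1ccccc1)(c1ccccc1)c1ccccc1.[Cl-]; water, O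
Why: Wittig methoxymethylenation followed by mild acid hydrolysis of the enol ether is a standard one-carbon homologation, and the allylsilane should tolerate dilute aqueous acid because protodesilylation would require protonation at the more substituted alkene carbon.

**Step 9**
Reactants: 15 (the silyl pentanal)
Product: 17 (4R)-4-[(1S,4R)-4-hydroxy-4-methylcyclohex-2-en-1-yl]pentanal, via epoxysilane 16 (not isolated)
Conditions: mCPBA (1.0 equiv), NaHCO3, CH2Cl2, −20 °C; then Bu4NF/AcOH (1:1), THF, 0 °C
Reagents that add atoms: 3-chloroperoxybenzoic acid, OOC(=O)c1cccc(Cl)c1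
Why: The electron-rich trisubstituted allylsilane alkene is epoxidised much faster than the aldehyde is oxidised and on the face opposite to silicon (anti SE2′ course), and fluoride then triggers anti β-elimination of silicon and the adjacent C–O bond (Peterson-type opening of a β,γ-epoxysilane), which moves the double bond and leaves the tertiary hydroxyl trans to the side chain, its configuration relayed from the C–Si centre.

**Step 10**
Reactants: 9 methyl (triphenylphosphoranylidene)acetate; 18 5-bromo-2-methylpent-2-ene
Product: 20 methyl 6-methyl-2-(triphenylphosphoranylidene)hept-5-enoate, via phosphonium bromide 19 (not isolated)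
Conditions: NaI (10 mol%), MeCN, 80 °C; then aq. NaOH, CH2Cl2, rt
Reagents that add atoms: none
Why: C-alkylation of the stabilised ylide by the primary bromide (iodide catalysis) gives the phosphonium salt, which aqueous base deprotonates to the α-substituted stabilised ylide.

**Step 11**
Reactants: 17 (the hydroxy pentanal); 20 (the α-substituted ylide)
Product: 22 methyl (2E,4S,6R)-4-(anilinooxy)-6-[(1S,4R)-4-hydroxy-4-methylcyclohex-2-en-1-yl]-2-(4-methylpent-3-en-1-yl)hept-2-enoate, via aminoxy aldehyde 21 (not isolated)
Conditions: D-proline (20 mol%), PhNO (1.1 equiv, slow addition), CHCl3, 0 °C; then 20 (1.5 equiv), 0 °C to rt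
Reagents that add atoms: nitrosobenzene, O=Nc1ccccc1
Why: D-proline-catalysed O-selective nitroso aldol reaction (enamine α-aminoxylation) should set the α-carbon as S by hydrogen-bond-directed delivery of nitrosobenzene to one enamine face, and the labile α-oxy aldehyde is trapped in the same flask by Wittig reaction with the α-branched stabilised ylide, which gives the 2E trisubstituted enoate (ester trans to the oxygenated carbon).

**Step 12**
Reactants: 22 (the anilinooxy enoate)
Product: 23 methyl (2E,4S,6R)-4-hydroxy-6-[(1S,4R)-4-hydroxy-4-methylcyclohex-2-en-1-yl]-2-(4-methylpent-3-en-1-yl)hept-2-enoate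
Conditions: Zn, AcOH, THF, 0 °C to rt
Reagents that add atoms: none
Why: Zinc in acetic acid reduces the weak N–O bond selectively, while the enoate, the alkenes and the tertiary allylic alcohol should be inert at this temperature.

**Step 13**
Reactants: 23 (the diol enoate)
Product: 24 methyl (2E,4S,6R)-4-acetoxy-6-[(1S,4R)-4-hydroxy-4-methylcyclohex-2-en-1-yl]-2-(4-methylpent-3-en-1-yl)hept-2-enoate (target)
Conditions: Ac2O, pyridine, DMAP (5 mol%), CH2Cl2, 0 °C
Reagents that add atoms: acetic anhydride, CC(=O)OC(C)=O
Why: The secondary allylic alcohol is acylated under nucleophilic catalysis while the hindered tertiary allylic alcohol should stay free at 0 °C.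

**Compound list**

1 | 2-methylbut-1-en-3-yne | C=C(C)C#C | starting material
2 | dimethyl(phenyl)silane | C[SiH](C)c1ccccc1 | starting material
3 | (E)-dimethyl(3-methylbuta-1,3-dien-1-yl)phenylsilane | C=C(C)/C=C/[Si](C)(C)c1ccccc1 | intermediate
4 | (4S)-4-benzyl-1,3-oxazolidin-2-one | O=C1OC[C@H](Cc2ccccc2)N1 | starting material
5 | acryloyl chloride | C=CC(=O)Cl | starting material
6 | (4S)-3-acryloyl-4-benzyl-1,3-oxazolidin-2-one | C=CC(=O)N1[C@@H](Cc2ccccc2)COC1=O | intermediate
7 | (4S)-4-benzyl-3-{[(1S,2S)-2-(dimethylphenylsilyl)-4-methylcyclohex-3-en-1-yl]carbonyl}-1,3-oxazolidin-2-one | O=C([C@@H]1CCC(C)=C[C@@H]1[Si](C)(C)c1ccccc1)N1[C@@H](Cc2ccccc2)COC1=O | intermediate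
8 | [(1S,2S)-2-(dimethylphenylsilyl)-4-methylcyclohex-3-en-1-yl]methanol | OC[C@@H]1CCC(C)=C[C@@H]1[Si](C)(C)c1ccccc1 | intermediate
9 | methyl (triphenylphosphoranylidene)acetate | COC(=O)C=P(c1ccccc1)(c1ccccc1)c1ccccc1 | starting material
10 | (1S,2S)-2-(dimethylphenylsilyl)-4-methylcyclohex-3-ene-1-carbaldehyde | O=C[C@@H]1CCC(C)=C[C@@H]1[Si](C)(C)c1ccccc1 | intermediate
11 | methyl (2E)-3-[(1S,2R)-2-(dimethylphenylsilyl)-4-methylcyclohex-3-en-1-yl]prop-2-enoate | COC(=O)/C=C/[C@@H]1CCC(C)=C[C@@H]1[Si](C)(C)c1ccccc1 | intermediate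
12 | methyl (3R)-3-[(1S,2R)-2-(dimethylphenylsilyl)-4-methylcyclohex-3-en-1-yl]butanoate | COC(=O)C[C@@H](C)[C@@H]1CCC(C)=C[C@@H]1[Si](C)(C)c1ccccc1 | intermediate
13 | (3R)-3-[(1S,2R)-2-(dimethylphenylsilyl)-4-methylcyclohex-3-en-1-yl]butanal | O=CC[C@@H](C)[C@@H]1CCC(C)=C[C@@H]1[Si](C)(C)c1ccccc1 | intermediate
14 | (4R)-1-methoxy-4-[(1S,2R)-2-(dimethylphenylsilyl)-4-methylcyclohex-3-en-1-yl]pent-1-ene (E/Z mixture) | COC=CC[C@@H](C)[C@@H]1CCC(C)=C[C@@H]1[Si](C)(C)c1ccccc1 | intermediate
15 | (4R)-4-[(1S,2R)-2-(dimethylphenylsilyl)-4-methylcyclohex-3-en-1-yl]pentanal | O=CCC[C@@H](C)[C@@H]1CCC(C)=C[C@@H]1[Si](C)(C)c1ccccc1 | intermediate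
16 | epoxysilane: 15 with the ring C3=C4 bond epoxidised on the face opposite to silicon and to the side chain | O=CCC[C@@H](C)[C@@H]1CC[C@@]2(C)O[C@H]2[C@@H]1[Si](C)(C)c1ccccc1 | intermediate
17 | (4R)-4-[(1S,4R)-4-hydroxy-4-methylcyclohex-2-en-1-yl]pentanal (hydroxyl trans to the side chain) | O=CCC[C@@H](C)[C@H]1C=C[C@](C)(O)CC1 | intermediate
18 | 5-bromo-2-methylpent-2-ene | CC(C)=CCCBr | starting material
19 | (1-methoxy-6-methyl-1-oxohept-5-en-2-yl)triphenylphosphonium bromide | COC(=O)C(CCC=C(C)C)[P+](c1ccccc1)(c1ccccc1)c1ccccc1.[Br-] | intermediate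
20 | methyl 6-methyl-2-(triphenylphosphoranylidene)hept-5-enoate | COC(=O)C(CCC=C(C)C)=P(c1ccccc1)(c1ccccc1)c1ccccc1 | intermediate
21 | (2S,4R)-2-(anilinooxy)-4-[(1S,4R)-4-hydroxy-4-methylcyclohex-2-en-1-yl]pentanal | O=C[C@@H](ONc1ccccc1)C[C@@H](C)[C@H]1C=C[C@](C)(O)CC1 | intermediate
22 | methyl (2E,4S,6R)-4-(anilinooxy)-6-[(1S,4R)-4-hydroxy-4-methylcyclohex-2-en-1-yl]-2-(4-methylpent-3-en-1-yl)hept-2-enoate | COC(=O)/C(=C/[C@H](C[C@@H](C)[C@H]1C=C[C@](C)(O)CC1)ONc1ccccc1)CCC=C(C)C | intermediate
23 | methyl (2E,4S,6R)-4-hydroxy-6-[(1S,4R)-4-hydroxy-4-methylcyclohex-2-en-1-yl]-2-(4-methylpent-3-en-1-yl)hept-2-enoate | COC(=O)/C(=C/[C@H](C[C@@H](C)[C@H]1C=C[C@](C)(O)CC1)O)CCC=C(C)C | intermediate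
24 | methyl (2E,4S,6R)-4-acetoxy-6-[(1S,4R)-4-hydroxy-4-methylcyclohex-2-en-1-yl]-2-(4-methylpent-3-en-1-yl)hept-2-enoate | COC(=O)/C(=C/[C@H](C[C@@H](C)[C@H]1C=C[C@](C)(O)CC1)OC(C)=O)CCC=C(C)C | target

**Step count and risks**

Total step count: 13. Longest linear sequence: 11 steps (steps 1, 3–9 and 11–13).

Steps most likely to fail:

Step 3. The regiocontrol may leak if the silyl group competes with the methyl group in the strongly polarised transition state. The allylsilane in the product may also be consumed under the Lewis acid, by conjugate allylation of a second chelated imide or by protodesilylation. Fallback: the cycloaddition is run without Lewis acid and without auxiliary under iminium catalysis. It sets out from 3, which is combined with acrolein and (5S)-5-benzyl-2,2,3-trimethylimidazolidin-4-one hydrochloride (20 mol%) in CH3NO2–H2O at rt; the antipodal catalyst is taken if the isoprene–acrolein model reaction shows the opposite sense. It comes back to the route at aldehyde 10, which is olefinated with 9 as in step 5. This fallback makes no new compound (F0).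

Step 6. Methyl transfer may be slow or unselective: γ-deprotonation of the γ-branched enoate by the Grignard reagent, 1,2-addition, or a mismatch between catalyst and substrate bias. Fallback: hydrogen instead of methyl is delivered to C3, by a catalyst whose sense follows the geraniol precedent. It sets out from 7:
- MeNHOMe·HCl/AlMe3 in CH2Cl2 gives the N-methoxy-N-methylamide F1.
- MeMgBr in THF at 0 °C gives the methyl ketone F2.
- Horner–Wadsworth–Emmons reaction with (EtO)2P(O)CH2CO2Et/NaH gives the (E)-β-methyl enoate F3.
- i-Bu2AlH gives the (E)-allylic alcohol F4.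
- H2 (30 atm) with Ru(OAc)2[(R)-BINAP] in MeOH should reduce only the allylic-alcohol double bond and give the (3R)-alcohol F5.
- Periodinane oxidation of F5 comes back to the route at 13.

Step 11. The configuration of the α-aminoxy aldehyde may erode during the slow Wittig reaction with the hindered ylide, and the limiting aldehyde may be lost to excess nitrosobenzene. Fallback: the oxygen is introduced as a benzoate by a sterically shielding amine catalyst, so that no N–O bond has to be cleaved. It sets out from 17:
- Dibenzoyl peroxide and (S)-2-(triphenylmethyl)pyrrolidine (10 mol%) in THF at 0 °C give the more robust α-benzoyloxy aldehyde F6.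
- Wittig reaction with 20 gives the γ-benzoyloxy enoate F7.
- K2CO3 in MeOH at 0 °C removes the benzoate and comes back to the route at 23.

Further compounds
F0 | step 3 | none | none
F1 | step 6 | (1S,2S)-2-(dimethylphenylsilyl)-N-methoxy-N,4-dimethylcyclohex-3-ene-1-carboxamide | CON(C)C(=O)[C@@H]1CCC(C)=C[C@@H]1[Si](C)(C)c1ccccc1
F2 | step 6 | 1-[(1S,2S)-2-(dimethylphenylsilyl)-4-methylcyclohex-3-en-1-yl]ethan-1-one | CC(=O)[C@@H]1CCC(C)=C[C@@H]1[Si](C)(C)c1ccccc1
F3 | step 6 | ethyl (2E)-3-[(1S,2S)-2-(dimethylphenylsilyl)-4-methylcyclohex-3-en-1-yl]but-2-enoate | CCOC(=O)/C=C(\C)[C@@H]1CCC(C)=C[C@@H]1[Si](C)(C)c1ccccc1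
F4 | step 6 | (2E)-3-[(1S,2S)-2-(dimethylphenylsilyl)-4-methylcyclohex-3-en-1-yl]but-2-en-1-ol | OC/C=C(\C)[C@@H]1CCC(C)=C[C@@H]1[Si](C)(C)c1ccccc1
F5 | step 6 | (3R)-3-[(1S,2R)-2-(dimethylphenylsilyl)-4-methylcyclohex-3-en-1-yl]butan-1-ol | OCC[C@@H](C)[C@@H]1CCC(C)=C[C@@H]1[Si](C)(C)c1ccccc1
F6 | step 11 | (2S,4R)-2-(benzoyloxy)-4-[(1S,4R)-4-hydroxy-4-methylcyclohex-2-en-1-yl]pentanal | O=C[C@@H](OC(=O)c1ccccc1)C[C@@H](C)[C@H]1C=C[C@](C)(O)CC1
F7 | step 11 | methyl (2E,4S,6R)-4-(benzoyloxy)-6-[(1S,4R)-4-hydroxy-4-methylcyclohex-2-en-1-yl]-2-(4-methylpent-3-en-1-yl)hept-2-enoate | COC(=O)/C(=C/[C@H](C[C@@H](C)[C@H]1C=C[C@](C)(O)CC1)OC(=O)c1ccccc1)CCC=C(C)C
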